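## Retrosynthetic overview

1. Atom labels: ring A = C1–C5/C10 and ring B = C5–C10 (left decalin, C7=C8), linker C11–C12, ring C = C13–C18 and ring D = C17–C22 (right decalin); β is the face of the C10 and C18 methyls. The plan rests on ring C: the quaternary C18 methyl is syn to H17 (cis ring fusion) and flanks the chain carbon C13, which flanks the methyl-bearing C14. A C14 carbonyl therefore makes C18 the β-carbon of an enone and C13 its enolate carbon.
2. Target ⇐ C14 ketone 22: the C14 methyl comes from methylenation and radical hydrogenation, the C12 methylene from radical deoxygenation of an aldol carbinol.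
3. Key disconnection: C18–CH3 and C12–C13, made in one operation by conjugate addition of Me2CuLi to ring C/D octalone 8 and aldol addition of the resulting C13 enolate to left-half aldehyde 17.
4. Rings A/B have the same substitution and absolute configuration as rings D/C, so 17 is made from the same octalone 8: conjugate methylation with silyl trapping (C10), fluoride-mediated alkylation of the silyl enol ether (C9–C11), C7=C8 enol triflate, methyl coupling at C8, ester to aldehyde.
5. Octalone 8 comes from 6-methoxy-2-tetralone. Both six-membered carbocycles are present from the start, so no ring is built by C–C bond formation: ring D (ring A) is fixed first by gem-dimethylation and asymmetric reduction, then the anisole ring is turned into the ring C (ring B) enone by Birch reduction and acid.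

Key step: step 10

Remark: when 8 is used for the left half its atoms C13, C14, C15, C16, C17, C18, C19, C20, C21, C22 become C9, C8, C7, C6, C5, C10, C1, C2, C3, C4. The C12 carbinol configuration of aldol 20 is drawn for the expected anti adduct and is assumed to be of no consequence, because C12 becomes a methylene group in step 12.

## Route

Step 1
Reactants: 1 6-methoxy-2-tetralone; 2 iodomethane
Product: 3 6-methoxy-1,1-dimethyl-3,4-dihydronaphthalen-2(1H)-one
Conditions: KOt-Bu (2.5 equiv), MeI (3 equiv), THF, 0 °C to rt
Reagents that add atoms: iodomethane, CI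
Why: Double enolate C-alkylation occurs at C1, the benzylic α-carbon that is activated by both the ketone and the arene, and gives the future C22 (C4) gem-dimethyl group.

Step 2
Reactants: 3 6-methoxy-1,1-dimethyl-3,4-dihydronaphthalen-2(1H)-one
Product: 4 (R)-6-methoxy-1,1-dimethyl-1,2,3,4-tetrahydronaphthalen-2-ol
Conditions: (S)-2-methyl-CBS-oxazaborolidine ((S)-1-methyl-3,3-diphenyltetrahydro-1H,3H-pyrrolo[1,2-c][1,3,2]oxazaborole, 10 mol %), BH3·SMe2, THF, −20 °C; MeOH
Reagents that add atoms: none
Why: Corey–Bakshi–Shibata reduction, in which the quaternary C1 acts as the large group and the methylene as the small one, so the (S)-catalyst should deliver hydride to give the (R)-carbinol that becomes C21 (and C3).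

Step 3
Reactants: 4 (R)-6-methoxy-1,1-dimethyl-1,2,3,4-tetrahydronaphthalen-2-ol
Product: 7 (4aS,6R)-6-hydroxy-5,5-dimethyl-4,4a,5,6,7,8-hexahydronaphthalen-2(3H)-one, via dihydroanisole 5 (not isolated), via unconjugated enone 6 (not isolated)
Conditions: Li, NH3(l), t-BuOH, THF, −78 to −33 °C; then 2 M HCl, THF, rt; chromatography, minor C17 epimer resubmitted to the acid
Reagents that add atoms: water, O
Why: Birch reduction of the anisole ring gives the 2,5-dihydroanisole, acid hydrolyses its enol ether and moves the C17=C18 bond into conjugation, and C17 is set by reversible γ-protonation of the dienol, which should favour the epimer with H17 trans to the C21 oxygen because that epimer keeps the hydroxyl equatorial on the ring D chair; the preference is expected to be moderate, hence the separation and recycling.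

Step 4
Reactants: 7 (4aS,6R)-6-hydroxy-5,5-dimethyl-4,4a,5,6,7,8-hexahydronaphthalen-2(3H)-one
Product: 8 (4aS,6R)-6-(tert-butyldimethylsilyloxy)-5,5-dimethyl-4,4a,5,6,7,8-hexahydronaphthalen-2(3H)-one
Conditions: TBSOTf, 2,6-lutidine, CH2Cl2, −78 to 0 °C
Reagents that add atoms: tert-butyldimethylsilyl trifluoromethanesulfonate, CC(C)(C)[Si](C)(C)OS(=O)(=O)C(F)(F)F
Why: Silylation of the hindered neopentyl-type secondary alcohol with the silyl triflate is much faster than silylation of the enone oxygen at low temperature.

Step 5
Reactants: 8 ring C/D octalone (here the ring B/A precursor); 9 lithium dimethylcuprate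
Product: 10 trimethylsilyl enol ether (C8=C9–OSiMe3 in left-half numbering, C13=C14 in right-half numbering) of the C10 (C18) methylated cis-decalone
Conditions: Me2CuLi (from CuI and MeLi), Me3SiCl, Et3N, Et2O–THF, −78 to 0 °C; cold aq. NaHCO3
Reagents that add atoms: lithium dimethylcuprate, [Li+].C[Cu-]C; chlorotrimethylsilane, C[Si](C)(C)Cl
Why: Chlorosilane-accelerated Gilman conjugate addition, in which the methyl enters C10 axially on the face of H5 (the other face would bring it syn-diaxial to the axial C4 methyl) to give the cis-fused decalin, while Me3SiCl captures the enolate oxygen as the C–C bond forms, so the regiodefined silyl enol ether is obtained free of copper salts and no metal enolate accumulates.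

Step 6
Reactants: 10 trimethylsilyl enol ether; 11 ethyl bromoacetate
Product: 13 left-half keto ester (C8 ketone; C9β CH2CO2Et; C10β methyl; H5β; C3α OTBS), via ammonium enolate 12 (not isolated)
Conditions: BnMe3N+F− (1.1 equiv, dried), BrCH2CO2Et, 4 Å MS, THF, 0 °C to rt
Reagents that add atoms: ethyl bromoacetate, CCOC(=O)CBr
Why: Fluoride-mediated regiospecific alkylation of a silyl enol ether, in which fluoride removes the trimethylsilyl group far faster than it attacks the hindered secondary silyl ether, the quaternary ammonium enolate is alkylated at C9 by the reactive α-bromo ester before proton exchange to C7 can occur, and the chain should enter on the β face cis to the C10 methyl because the α face is covered by the axial C4 carbon of ring A and its methyl, which is also the equatorial and more stable arrangement at the epimerisable C9.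

Step 7
Reactants: 13 left-half keto ester
Product: 14 C7=C8 enol triflate of 13
Conditions: KN(SiMe3)2, THF, −78 °C; PhNTf2, −78 to 0 °C
Reagents that add atoms: N-phenylbis(trifluoromethanesulfonimide), O=S(=O)(N(c1ccccc1)S(=O)(=O)C(F)(F)F)C(F)(F)F
Why: Kinetic deprotonation takes the C7 methylene of the ketone and not the hindered C9 methine or the less acidic ester, and O-triflation fixes the position of the ring B double bond without touching C9.

Step 8
Reactants: 14 C7=C8 enol triflate; 15 methylmagnesium bromide
Product: 16 left-half ethyl ester with C7=C8 alkene and C8 methyl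
Conditions: Fe(acac)3 (10 mol %), MeMgBr, THF–NMP, −30 to 0 °C
Reagents that add atoms: methylmagnesium bromide, C[Mg]Br
Why: Iron-catalysed Kumada-type cross-coupling of an alkenyl triflate with a methyl Grignard reagent is fast at low temperature and tolerates the ester, and it installs the C8 methyl on the C7=C8 alkene.

Step 9
Reactants: 16 left-half ethyl ester
Product: 17 left-half aldehyde (C12 = CHO)
Conditions: i-Bu2AlH (1.1 equiv), CH2Cl2, −78 °C; MeOH, then aq. KNaC4H4O6
Reagents that add atoms: none
Why: Partial ester reduction stops at the tetrahedral aluminium hemiacetal at −78 °C, which is stabilised by the branched C9 neighbour and gives the aldehyde on work-up.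

Step 10
Reactants: 8 ring C/D octalone; 9 lithium dimethylcuprate; 17 left-half aldehyde
Product: 20 anti aldol adduct (C12 carbinol; C14 ketone; full carbon skeleton except the C14 methyl), via lithium enolate 18 (not isolated), via zinc enolate 19 (not isolated)
Conditions: Me2CuLi (from CuI and MeLi), Et2O, 0 °C; ZnCl2 (Et2O), −78 °C; then 17, THF, −78 to −40 °C; aq. NH4Cl
Reagents that add atoms: lithium dimethylcuprate, [Li+].C[Cu-]C
Why: Me2CuLi forms a π-complex with the enone of 8, oxidative addition gives a β-cuprio enolate of trivalent copper, and reductive elimination makes the C18–CH3 bond and lithium enolate 18, regiodefined at C13=C14. Transmetalation with ZnCl2 gives zinc enolate 19, which adds to the aldehyde carbon C12 of 17 through a closed six-membered Zimmerman–Traxler transition state to form the C12–C13 bond; the closest known reaction type is the three-component conjugate addition–aldol coupling of cyclic enones with organocopper reagents and aldehydes. No ring is closed in this step. C18 is set by axial attack on the face that carries H17, the normal cis-selective course for Δ1(8a)-2-octalones, and attack on the other face would push the incoming methyl into a 1,3-diaxial contact with the axial C22 methyl. C13 is set by attack of the aldehyde on the β face of the cis-fused enolate, because the α face is covered by the axial C22 carbon of ring D and its inward methyl, and the chain is then equatorial on ring C, the arrangement that equilibration at this epimerisable centre would also favour. The step therefore needs face selectivity at C18 and C13 and regiocontrol of the enolate, which are secured by the C17/C22 substitution of ring D, by the cis fusion just created, and by generating the enolate through conjugate addition instead of deprotonation.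

Step 11
Reactants: 20 anti aldol adduct
Product: 21 O-(C12) 1H-imidazole-1-carbothioate of 20
Conditions: 1,1'-thiocarbonyldiimidazole, DMAP (cat.), ClCH2CH2Cl, 70 °C
Reagents that add atoms: 1,1'-thiocarbonyldiimidazole, S=C(n1ccnc1)n1ccnc1
Why: Thiocarbamate formation for a Barton–McCombie deoxygenation proceeds without strong base, which avoids retro-aldol cleavage and leaves the hindered C13 methine untouched.

Step 12
Reactants: 21 C12 imidazolyl thiocarbamate
Product: 22 C14 ketone with C11–C12 ethylene linker (C13β chain)
Conditions: Bu3SnH, AIBN (cat.), toluene, 100 °C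
Reagents that add atoms: none
Why: Barton–McCombie radical deoxygenation (stannyl radical addition to C=S, β-scission to the secondary C12 radical, hydrogen transfer from Bu3SnH) removes the carbinol oxygen without involving C13, so both C12 epimers converge and the C13 configuration from step 10 is kept.

Step 13
Reactants: 22 C14 ketone; 23 dimethyltitanocene Cp2TiMe2
Product: 24 C14 exocyclic methylene compound
Conditions: Cp2TiMe2, toluene, 70 °C, dark
Reagents that add atoms: dimethyltitanocene, C[Ti+2]C.[cH-]1cccc1.[cH-]1cccc1
Why: Petasis olefination through Cp2Ti=CH2 and an oxatitanacyclobutane is non-basic, so the hindered and enolisable C14 ketone is methylenated without epimerisation at C13.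

Step 14
Reactants: 24 C14 exocyclic methylene compound
Product: 25 bis(tert-butyldimethylsilyl) ether of the target
Conditions: Mn(dpm)3 (tris(2,2,6,6-tetramethyl-3,5-heptanedionato)manganese, 10 mol %), PhSiH3 (1.1 equiv), t-BuOOH, i-PrOH, rt
Reagents that add atoms: none
Why: Hydrogen-atom-transfer hydrogenation (Mn–H gives H• to the terminal CH2, then the tertiary C14 radical takes the second hydrogen) should be faster for the 1,1-disubstituted alkene than for the hindered trisubstituted C7=C8 bond and should give the more stable C14 epimer, methyl equatorial and trans to the C13 chain, because the other epimer would place the methyl syn-axial to the C18 methyl.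

Step 15
Reactants: 25 bis(tert-butyldimethylsilyl) ether of the target
Product: 26 CNP0194061.2 (target diol)
Conditions: Bu4NF, THF, 60 °C
Reagents that add atoms: none
Why: Fluoride cleaves both hindered silyl ethers through Si–F bond formation under basic conditions that leave the C7=C8 alkene in place.

## Compound list

1 | 6-methoxy-3,4-dihydronaphthalen-2(1H)-one (6-methoxy-2-tetralone) | COc1ccc2CC(=O)CCc2c1 | starting material
2 | iodomethane | CI | starting material
3 | 6-methoxy-1,1-dimethyl-3,4-dihydronaphthalen-2(1H)-one | COc1ccc2c(c1)CCC(=O)C2(C)C | intermediate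
4 | (R)-6-methoxy-1,1-dimethyl-1,2,3,4-tetrahydronaphthalen-2-ol | COc1ccc2c(c1)CC[C@@H](O)C2(C)C | intermediate
5 | (R)-6-methoxy-1,1-dimethyl-1,2,3,4,5,8-hexahydronaphthalen-2-ol (2,5-dihydroanisole) | COC1=CCC2=C(C1)CC[C@@H](O)C2(C)C | intermediate (not isolated)
6 | (R)-6-hydroxy-5,5-dimethyl-3,4,5,6,7,8-hexahydronaphthalen-2(1H)-one (C17=C18 enone) | O=C1CCC2=C(C1)CC[C@@H](O)C2(C)C | intermediate (not isolated)
7 | (4aS,6R)-6-hydroxy-5,5-dimethyl-4,4a,5,6,7,8-hexahydronaphthalen-2(3H)-one (H17 trans to the C21 hydroxyl) | O=C1CC[C@@H]2C(C)(C)[C@H](O)CCC2=C1 | intermediate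
8 | (4aS,6R)-6-(tert-butyldimethylsilyloxy)-5,5-dimethyl-4,4a,5,6,7,8-hexahydronaphthalen-2(3H)-one (ring C/D octalone: C14 ketone, C13=C18, C21α OTBS) | O=C1CC[C@@H]2C(C)(C)[C@H](O[Si](C)(C)C(C)(C)C)CCC2=C1 | intermediate (key-step precursor)
9 | lithium dimethylcuprate (formed from MeLi and CuI) | [Li+].C[Cu-]C | starting material (reagent, key-step precursor)
10 | trimethylsilyl enol ether (C8=C9–OSiMe3) of the C10-methylated cis-decalone, C3α OTBS | C1=C(O[Si](C)(C)C)CC[C@@H]2C(C)(C)[C@H](O[Si](C)(C)C(C)(C)C)CC[C@@]21C | intermediate
11 | ethyl bromoacetate | CCOC(=O)CBr | starting material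
12 | benzyltrimethylammonium C8=C9 enolate of the C10-methylated cis-decalone | C[N+](C)(C)Cc1ccccc1.C1=C([O-])CC[C@@H]2C(C)(C)[C@H](O[Si](C)(C)C(C)(C)C)CC[C@@]21C | intermediate (not isolated)
13 | left-half keto ester: ethyl ester of the C9β acetic acid, C8 ketone, C10β methyl, H5β, C4 gem-dimethyl, C3α OTBS | CCOC(=O)C[C@H]1C(=O)CC[C@@H]2C(C)(C)[C@H](O[Si](C)(C)C(C)(C)C)CC[C@@]21C | intermediate
14 | C7=C8 enol triflate of 13 | CCOC(=O)C[C@H]1C(OS(=O)(=O)C(F)(F)F)=CC[C@@H]2C(C)(C)[C@H](O[Si](C)(C)C(C)(C)C)CC[C@@]21C | intermediate
15 | methylmagnesium bromide | C[Mg]Br | starting material (reagent)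
16 | left-half ethyl ester with C7=C8 alkene and C8 methyl | CCOC(=O)C[C@H]1C(C)=CC[C@@H]2C(C)(C)[C@H](O[Si](C)(C)C(C)(C)C)CC[C@@]21C | intermediate
17 | left-half aldehyde (C12 = CHO; C7=C8, C8 and C10 methyls, C9β chain, H5β, C3α OTBS) | CC1=CC[C@@H]2C(C)(C)[C@H](O[Si](C)(C)C(C)(C)C)CC[C@]2(C)[C@H]1CC=O | intermediate (key-step precursor)
18 | lithium C13=C14 enolate of the C18-methylated cis-decalone | [Li+].C1=C([O-])CC[C@@H]2C(C)(C)[C@H](O[Si](C)(C)C(C)(C)C)CC[C@@]21C | intermediate (not isolated)
19 | chlorozinc C13=C14 enolate | C1=C(O[Zn]Cl)CC[C@@H]2C(C)(C)[C@H](O[Si](C)(C)C(C)(C)C)CC[C@@]21C | intermediate (not isolated)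
20 | anti aldol adduct: C12 carbinol, C14 ketone, C13β chain, C18β methyl, H17β, both carbinols as OTBS | CC1=CC[C@@H]2C(C)(C)[C@H](O[Si](C)(C)C(C)(C)C)CC[C@]2(C)[C@H]1C[C@H](O)[C@H]1C(=O)CC[C@@H]2C(C)(C)[C@H](O[Si](C)(C)C(C)(C)C)CC[C@@]21C | intermediate (key-step product)
21 | O-(C12) 1H-imidazole-1-carbothioate of 20 | CC1=CC[C@@H]2C(C)(C)[C@H](O[Si](C)(C)C(C)(C)C)CC[C@]2(C)[C@H]1C[C@H](OC(=S)n1ccnc1)[C@H]1C(=O)CC[C@@H]2C(C)(C)[C@H](O[Si](C)(C)C(C)(C)C)CC[C@@]21C | intermediate
22 | C14 ketone with C11–C12 ethylene linker | CC1=CC[C@@H]2C(C)(C)[C@H](O[Si](C)(C)C(C)(C)C)CC[C@]2(C)[C@H]1CC[C@H]1C(=O)CC[C@@H]2C(C)(C)[C@H](O[Si](C)(C)C(C)(C)C)CC[C@@]21C | intermediate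
23 | dimethyltitanocene Cp2TiMe2 | C[Ti+2]C.[cH-]1cccc1.[cH-]1cccc1 | starting material (reagent)
24 | C14 exocyclic methylene compound | CC1=CC[C@@H]2C(C)(C)[C@H](O[Si](C)(C)C(C)(C)C)CC[C@]2(C)[C@H]1CC[C@H]1C(=C)CC[C@@H]2C(C)(C)[C@H](O[Si](C)(C)C(C)(C)C)CC[C@@]21C | intermediate
25 | bis(tert-butyldimethylsilyl) ether of the target (C14α methyl) | CC1=CC[C@@H]2C(C)(C)[C@H](O[Si](C)(C)C(C)(C)C)CC[C@]2(C)[C@H]1CC[C@H]1[C@H](C)CC[C@@H]2C(C)(C)[C@H](O[Si](C)(C)C(C)(C)C)CC[C@@]21C | intermediate
26 | CNP0194061.2 | CC1=CC[C@@H]2C(C)(C)[C@H](O)CC[C@]2(C)[C@H]1CC[C@H]1[C@H](C)CC[C@@H]2C(C)(C)[C@H](O)CC[C@@]21C | target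

## Step count and risks

Total step count: 15. Longest linear sequence: 15 steps (1 → 8 → 10 → 17 → 20 → 26; octalone 8 enters at step 5 and again at step 10).

Steps most likely to fail:

1. Step 10. The hindered C13 enolate may be trapped incompletely by the enolisable aldehyde (proton transfer, retro-aldol on warming), or the aldehyde may approach from the wrong face. Fallback, from silyl enol ether 10 and aldehyde 17 back to 20: the methyl addition and the C12–C13 bond formation are separated. Compound 10, already isolated copper-free in step 5, is the C13=C14 silyl enol ether of the ring C/D half. A Mukaiyama aldol addition of 10 to 17 (BF3·OEt2, CH2Cl2, −78 °C), which runs through an open transition state with the aldehyde activated by the Lewis acid, should give 20 after aqueous work-up. This fallback makes no compound that the compound list lacks (F0).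

2. Step 6. Protonation of the desilylated enolate or proton exchange may outrun C-alkylation at the neopentyl-type C9, or the chain may enter on the wrong face. Fallback, from 10 back to 16, forming the C9–C11 bond by a sigmatropic shift instead. CsF and PhNTf2 in DME at rt convert 10 directly into the C8 enol triflate F1 (C8=C9). Fe(acac)3-catalysed coupling with MeMgBr (15) gives the 8,10-dimethyl C8=C9 alkene F2. SeO2 (cat.)/t-BuOOH in CH2Cl2 hydroxylates the ring methylene C7 (ene reaction at C9 on the β face, then 2,3-shift) and should give the 7β-allylic alcohol F3. Johnson–Claisen rearrangement of F3 with MeC(OEt)3 and catalytic propionic acid at 140 °C transfers the C7–O bond suprafacially into the C9β–C11 bond and moves the alkene to C7=C8, which gives ester 16.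

3. Step 14. Chemoselectivity may be lost (reduction or migration of the C7=C8 bond), or hydrogen may be delivered to the other face of the C14 radical. Fallback, from 22 back to 25, placing an epimerisable group on C14. Wittig reaction with Ph3P=CHOMe (from the phosphonium chloride and KN(SiMe3)2, THF) gives the C14 methoxymethylene compound F4. Brief hydrolysis with dilute HCl in THF and then K2CO3 in MeOH equilibrates the formyl group to the equatorial position trans to the C13 chain and gives the 14α-carbaldehyde F5. N2H4·H2O in EtOH gives the hydrazone F6, and KOt-Bu in DMSO at rt (Wolff–Kishner reduction) converts it into the C14 methyl compound 25.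

## Further compounds

F0 | step 10 | none | none
F1 | step 6 | C8 enol triflate (C8=C9) of the C10-methylated left-half ketone | C1=C(OS(=O)(=O)C(F)(F)F)CC[C@@H]2C(C)(C)[C@H](O[Si](C)(C)C(C)(C)C)CC[C@@]21C
F2 | step 6 | 8,10-dimethyl C8=C9 alkene | C1=C(C)CC[C@@H]2C(C)(C)[C@H](O[Si](C)(C)C(C)(C)C)CC[C@@]21C
F3 | step 6 | 7β-allylic alcohol of F2 | C1=C(C)[C@@H](O)C[C@@H]2C(C)(C)[C@H](O[Si](C)(C)C(C)(C)C)CC[C@@]21C
F4 | step 14 | C14 methoxymethylene compound (E/Z mixture) | CC1=CC[C@@H]2C(C)(C)[C@H](O[Si](C)(C)C(C)(C)C)CC[C@]2(C)[C@H]1CC[C@H]1C(=COC)CC[C@@H]2C(C)(C)[C@H](O[Si](C)(C)C(C)(C)C)CC[C@@]21C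
F5 | step 14 | 14α-carbaldehyde | CC1=CC[C@@H]2C(C)(C)[C@H](O[Si](C)(C)C(C)(C)C)CC[C@]2(C)[C@H]1CC[C@H]1[C@H](C=O)CC[C@@H]2C(C)(C)[C@H](O[Si](C)(C)C(C)(C)C)CC[C@@]21C
F6 | step 14 | hydrazone of F5 | CC1=CC[C@@H]2C(C)(C)[C@H](O[Si](C)(C)C(C)(C)C)CC[C@]2(C)[C@H]1CC[C@H]1[C@H](C=NN)CC[C@@H]2C(C)(C)[C@H](O[Si](C)(C)C(C)(C)C)CC[C@@]21C
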